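**Target stalls.** The target in the alpha run stops growing while the electrophile keeps falling: between 50.0 min and 120 min the electrophile drops 8.9 percentage points and the target gains 0.6 points.

| setting | gamma | alpha | red | ochre |
|---|---|---|---|---|
| electrophile | 0.083 M | 0.36 M | 0.25 M | 0.068 M |
| nucleophile | 0.102 M | 0.102 M | 0.102 M | 0.102 M |
| free base | 0.204 M | 0.204 M | 0.204 M | 0.204 M |
| protic impurity | 0.0136 M | 0.0136 M | 0.0136 M | 0.0136 M |
| remark | run made earlier | run made earlier |  |  |
| time |  |  | 15 h | 4.0 h |

| run | time / min | target / % | electrophile / % |
|---|---|---|---|
| gamma | 15.0 | 4.1 | 94.8 |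
| gamma | 40.0 | 11.5 | 88.1 |
| gamma | 80.0 | 19.1 | 78.2 |
| gamma | 120 | 23.5 | 71.4 |
| alpha | 10.0 | 2.3 | 97.4 |
| alpha | 20.0 | 4.9 | 93.8 |
| alpha | 50.0 | 6.9 | 88.3 |
| alpha | 120 | 7.5 | 79.4 |

(each reading ± 0.5 percentage points)

- the winner by amount of target, in percent of the electrophile charged; "neither" if no more than 2 percentage points parts them (red / ochre / neither)
- how much target is there at the end, in percent of the electrophile charged: red
- how much target is there at the end, in percent of the electrophile charged: ochre



**Stall share.** In red the nucleophile is the limiting reagent, charged at 0.102 M, less than the 0.25 M of electrophile. So I reckon on its charge. The stall share is the fraction of the nucleophile charge standing as target when the target stops rising, and the alpha reading gives 26.5%.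

**Bench note.** My reckoning puts the stall level of red at 10.8% of its electrophile charge, and that of ochre at 39.7%, higher than red's. Don't count on a longer time in red: the alpha readings show electrophile leaving with the target flat. Watch for that same pattern.

**The forecast.** It says ochre, with red at 11% and ochre at 33%, because “some limited pool caps the target”. Its ochre value is an amount at 4.0 h, while my figure is a stall level.

**The flask.** Red ends at 6.36% and ochre at 34.8%, so ochre leads. Red stood at 9.51% at 7.50 h, so its target falls late, and at 15.0 h red makes target at 0.591 of the rate it uses it up. Time is what would break the forecast for red: at 150 h red holds 0%. Red's end equals 15.6% of the nucleophile charge, less than the stall share of 26.5%.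

    electrophile + nucleophile → acid set free + target (k = 0.0334 L mol⁻¹ min⁻¹)
    nucleophile + acid set free ⇌ protonated nucleophile, settled at all times (K = 3600 L mol⁻¹)
    acid set free + free base ⇌ salt of the base (K = 11000 L mol⁻¹, k = 2.61 L mol⁻¹ min⁻¹)
    electrophile + target → side product (k = 0.0249 L mol⁻¹ min⁻¹)
    nucleophile + target → over-reaction product (k = 0.00262 L mol⁻¹ min⁻¹)
    protic impurity + free base → quenched reagent (k = 0.547 L mol⁻¹ min⁻¹)

**Second flask.** With 0.17 M of nucleophile in red, the stall share gives 18.0%. That flask gives 14.0%, again less than the stall level.

(The earlier runs and the new flask come from a simulation from invented constants, and the scatter is random.)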